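**Strategy**

Ring A (cyclohexane: C1 carbinol, C2 methylidene carbon, C3–C5 CH2, C6 CMe2) is disconnected across its unsubstituted C3–C4 edge. One rhodium-catalysed insertion of ethylene into the C2(O)–C5H2 bond of an enantiopure 2-silyloxy-2-alkyl-3,3-dimethylcyclobutanone forms C2–C3 and C4–C5 together; the cleaved four-membered-ring bond is absent from the target and exists only to store strain. The step exploits C2 as a latent ketone flanked by quaternary C1 and by C5H2 next to quaternary C6, which should direct the cleavage and block β-hydride loss. C1 is set beforehand by CBS reduction and hydroxyl-directed epoxidation; the 1,2-dioxane is closed late by peroxysilylation and oxa-Michael addition, and the methylidene is unmasked last by Peterson elimination.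

Key step: step 8

Atom labels: ring A C1–C6 as above; chain C7, C8; dioxane carbons C3′ (CH), C4′, C5′, C6′ (quaternary); propionate α-carbon Cα.

Remark on stereocontrol: only C1 is set under reagent control (steps 3–4). C6′ forms without facial control in step 13 and C3′/Cα under substrate control in step 14. The required (3′S,6′R,αS) series is therefore one of several diastereomers and is to be isolated by chromatography after step 14; the enantiomer of the target cannot form.

**Route**

Step 1
Reactants: 1 ethyl (2-methyl-1,3-dioxolan-2-yl)acetate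
Product: 2 (2-methyl-1,3-dioxolan-2-yl)acetaldehyde
Conditions: iBu2AlH, CH2Cl2, −78 °C
Reagents that add atoms: none
Why: Partial ester reduction: at low temperature the aluminium hemiacetal persists and collapses to the aldehyde only on work-up, leaving the ketal untouched.

Step 2
Reactants: 3 3,3-dimethylcyclobutan-1-one; 2 (2-methyl-1,3-dioxolan-2-yl)acetaldehyde
Product: 6 3,3-dimethyl-2-[2-(2-methyl-1,3-dioxolan-2-yl)ethylidene]cyclobutan-1-one (E/Z mixture), via aldol adduct 4 (not isolated), via mesylate 5 (not isolated)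
Conditions: LiN(iPr)2, THF, −78 °C; then 2; then MeSO2Cl, Et3N, −78 °C to rt
Reagents that add atoms: none
Why: Aldol condensation: the lithium enolate (both α-positions of 3 are equivalent) adds to the aldehyde, and mesylation with E1cB elimination gives the exocyclic enone, whose geometry is irrelevant because that carbon becomes C7H2.

Step 3
Reactants: 6 3,3-dimethyl-2-[2-(2-methyl-1,3-dioxolan-2-yl)ethylidene]cyclobutan-1-one
Product: 7 (1R)-3,3-dimethyl-2-[2-(2-methyl-1,3-dioxolan-2-yl)ethylidene]cyclobutan-1-ol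
Conditions: (S)-1-methyl-3,3-diphenyl-tetrahydro-1H,3H-pyrrolo[1,2-c][1,3,2]oxazaborole ((S)-Me-CBS, 20 mol %), catecholborane, toluene, −78 °C
Reagents that add atoms: none
Why: Corey–Bakshi–Shibata reduction: with the alkylidene arm as the large group, the standard model for enones predicts hydride delivery to the face that gives the (R)-allylic alcohol.

Step 4
Reactants: 7 (1R)-3,3-dimethyl-2-[2-(2-methyl-1,3-dioxolan-2-yl)ethylidene]cyclobutan-1-ol
Product: 8 (3S,4R)-6,6-dimethyl-2-[(2-methyl-1,3-dioxolan-2-yl)methyl]-1-oxaspiro[2.3]hexan-4-ol (epoxide oxygen syn to OH; both C2 epimers)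
Conditions: VO(acac)2 (cat.), tBuOOH, CH2Cl2, 0 °C
Reagents that add atoms: tert-butyl hydroperoxide CC(C)(C)OO
Why: Hydroxyl-directed vanadium-catalysed epoxidation delivers oxygen to the alkene face syn to the neighbouring hydroxyl, which fixes the tertiary C–O bond of the future C1 relative to the carbinol set in step 3.

Step 5
Reactants: 8 (3S,4R)-6,6-dimethyl-2-[(2-methyl-1,3-dioxolan-2-yl)methyl]-1-oxaspiro[2.3]hexan-4-ol
Product: 9 (1R,2S)-3,3-dimethyl-2-[2-(2-methyl-1,3-dioxolan-2-yl)ethyl]cyclobutane-1,2-diol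
Conditions: LiAlH4, THF, 0 °C to rt
Reagents that add atoms: none
Why: Hydride opens the epoxide by SN2 attack at its less substituted carbon (future C7), so the tertiary C–O bond and its configuration are retained.

Step 6
Reactants: 9 (1R,2S)-3,3-dimethyl-2-[2-(2-methyl-1,3-dioxolan-2-yl)ethyl]cyclobutane-1,2-diol
Product: 10 (2S)-2-hydroxy-3,3-dimethyl-2-[2-(2-methyl-1,3-dioxolan-2-yl)ethyl]cyclobutan-1-one
Conditions: SO3·pyridine, DMSO, iPr2NEt, CH2Cl2, 0 °C
Reagents that add atoms: none
Why: Parikh–Doering oxidation converts the secondary alcohol to the ketone without glycol cleavage; the relay stereocentre is erased and only the tertiary one remains.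

Step 7
Reactants: 10 (2S)-2-hydroxy-3,3-dimethyl-2-[2-(2-methyl-1,3-dioxolan-2-yl)ethyl]cyclobutan-1-one
Product: 11 (2S)-3,3-dimethyl-2-[2-(2-methyl-1,3-dioxolan-2-yl)ethyl]-2-(triethylsilyloxy)cyclobutan-1-one
Conditions: Et3SiOTf, 2,6-lutidine, CH2Cl2, −78 to 0 °C
Reagents that add atoms: triethylsilyl trifluoromethanesulfonate CC[Si](CC)(CC)OS(=O)(=O)C(F)(F)F
Why: Silyl triflate with a hindered base silylates the tertiary α-hydroxyl, removing the free alcohol before the rhodium step.

Step 8
Reactants: 11 (2S)-3,3-dimethyl-2-[2-(2-methyl-1,3-dioxolan-2-yl)ethyl]-2-(triethylsilyloxy)cyclobutan-1-one; 12 ethylene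
Product: 13 (2S)-3,3-dimethyl-2-[2-(2-methyl-1,3-dioxolan-2-yl)ethyl]-2-(triethylsilyloxy)cyclohexan-1-one
Conditions: [Rh(C2H4)2Cl]2 (5 mol %), P(3,5-(CF3)2C6H3)3 (20 mol %), ethylene (20 bar), 1,4-dioxane, 130 °C
Reagents that add atoms: none
Why: Proposed new method: monovalent rhodium should add oxidatively into the strained C2(O)–C5H2 bond of 11 to give a five-membered acyl–alkyl rhodacycle of trivalent rhodium, ethylene then inserts into a Rh–C bond (1,2-migratory insertion) to give a seven-membered rhodacycle, and C–C reductive elimination releases 13 and the catalyst. The closest known reactions are the intramolecular "cut-and-sew" carboacylation of cyclobutanones with tethered olefins and the intermolecular insertion of ethylene into the aryl–acyl bond of 1-indanones; to my knowledge an intermolecular ethylene insertion into a saturated cyclobutanone is not established. Ring A closes by reductive elimination from the seven-membered metallacycle, a formal (4+2) ring expansion in which C2–C3 and C4–C5 are made in the same catalytic turnover. No stereocentre is created, and C1 keeps its configuration because the C1–C2 bond is never broken. The step needs cleavage of the C(O)–CH2 bond and not of the C(O)–C1 bond, which the fully substituted, silyloxy-bearing C1 next to the gem-dimethyl carbon should secure on steric grounds. It also needs reductive elimination to outrun β-hydride elimination and decarbonylation: the first-formed Rh–CH2 alkyl sits on quaternary C6 and has no β-hydrogen, and ethylene pressure should suppress CO extrusion.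

Step 9
Reactants: 13 (2S)-3,3-dimethyl-2-[2-(2-methyl-1,3-dioxolan-2-yl)ethyl]-2-(triethylsilyloxy)cyclohexan-1-one
Product: 14 (2S)-3,3-dimethyl-2-(3-oxobutyl)-2-(triethylsilyloxy)cyclohexan-1-one
Conditions: pyridinium p-toluenesulfonate (cat.), acetone/H2O, 50 °C
Reagents that add atoms: water O
Why: Mild acid-catalysed ketal hydrolysis unmasks the methyl ketone (C6′) while the hindered tertiary silyl ether should persist.

Step 10
Reactants: 14 (2S)-3,3-dimethyl-2-(3-oxobutyl)-2-(triethylsilyloxy)cyclohexan-1-one; 15 (but-3-en-1-yl)triphenylphosphonium bromide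
Product: 16 (2S)-3,3-dimethyl-2-(3-methylhepta-3,6-dien-1-yl)-2-(triethylsilyloxy)cyclohexan-1-one (E/Z mixture at the trisubstituted alkene)
Conditions: 15, KN(SiMe3)2, THF, 0 °C; then 14, −78 °C to rt
Reagents that add atoms: none
Why: Wittig olefination: the unstabilised ylide should react at the unhindered methyl ketone and not at the ring ketone next to quaternary C1; the E/Z mixture is harmless because C6′ becomes sp3 in step 13.

Step 11
Reactants: 16 (2S)-3,3-dimethyl-2-(3-methylhepta-3,6-dien-1-yl)-2-(triethylsilyloxy)cyclohexan-1-one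
Product: 17 (2S)-3,3-dimethyl-2-(3-methylhepta-3,6-dien-1-yl)-2-(triethylsilyloxy)-1-[(trimethylsilyl)methyl]cyclohexan-1-ol (both C1 epimers of this ring numbering)
Conditions: Me3SiCH2Li, THF, −78 to 0 °C
Reagents that add atoms: (trimethylsilyl)methyllithium [Li]C[Si](C)(C)C
Why: 1,2-Addition of the small, weakly basic α-silyl organolithium (first half of a Peterson olefination) gives a β-hydroxysilane that masks the methylidene without a C=C bond through the radical step 13; the new carbinol centre is lost in step 15.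

Step 12
Reactants: 17 (2S)-3,3-dimethyl-2-(3-methylhepta-3,6-dien-1-yl)-2-(triethylsilyloxy)-1-[(trimethylsilyl)methyl]cyclohexan-1-ol; 18 methyl methacrylate
Product: 19 methyl (2E)-8-[(1S)-2-hydroxy-6,6-dimethyl-1-(triethylsilyloxy)-2-[(trimethylsilyl)methyl]cyclohexyl]-2,6-dimethylocta-2,6-dienoate (6E/6Z mixture)
Conditions: second-generation Hoveyda–Grubbs catalyst RuCl2(H2IMes)(=CH-C6H4-2-OiPr) (5 mol %), excess 18, CH2Cl2, 40 °C
Reagents that add atoms: none
Why: Olefin cross-metathesis of the terminal vinyl group with methyl methacrylate should give the (E)-trisubstituted enoate, the internal trisubstituted alkene being inert to the catalyst.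

Step 13
Reactants: 19 methyl (2E)-8-[(1S)-2-hydroxy-6,6-dimethyl-1-(triethylsilyloxy)-2-[(trimethylsilyl)methyl]cyclohexyl]-2,6-dimethylocta-2,6-dienoate
Product: 20 methyl (2E)-8-[(1S)-2-hydroxy-6,6-dimethyl-1-(triethylsilyloxy)-2-[(trimethylsilyl)methyl]cyclohexyl]-2,6-dimethyl-6-[(triethylsilyl)peroxy]oct-2-enoate (both C6′ epimers)
Conditions: Co(acac)2 (cat.), O2 (1 atm), Et3SiH, ClCH2CH2Cl, rt
Reagents that add atoms: dioxygen O=O; triethylsilane CC[SiH](CC)CC
Why: Isayama–Mukaiyama hydroperoxysilylation: cobalt-hydride hydrogen-atom transfer to C5′ gives the tertiary C6′ radical, which is trapped by O2 and silylated (Markovnikov); the electron-poor enoate should react more slowly, and no facial control at C6′ is expected.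

Step 14
Reactants: 20 methyl (2E)-8-[(1S)-2-hydroxy-6,6-dimethyl-1-(triethylsilyloxy)-2-[(trimethylsilyl)methyl]cyclohexyl]-2,6-dimethyl-6-[(triethylsilyl)peroxy]oct-2-enoate
Product: 22 methyl (2S)-2-[(3S,6R)-6-{2-[(1S)-2-hydroxy-6,6-dimethyl-1-(triethylsilyloxy)-2-[(trimethylsilyl)methyl]cyclohexyl]ethyl}-6-methyl-1,2-dioxan-3-yl]propanoate, via tertiary hydroperoxide 21 (not isolated)
Conditions: Et2NH, CF3CH2OH, rt; chromatographic separation of diastereomers
Reagents that add atoms: none
Why: Solvolysis of the O–Si bond frees the hydroperoxide, whose anion adds 6-exo-trig to the enoate (intramolecular oxa-Michael addition); C3′ is set in a chair-like closure with the ester arm equatorial and Cα by protonation of the ester enolate, both under substrate control only, so the required isomer must be separated.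

Step 15
Reactants: 22 methyl (2S)-2-[(3S,6R)-6-{2-[(1S)-2-hydroxy-6,6-dimethyl-1-(triethylsilyloxy)-2-[(trimethylsilyl)methyl]cyclohexyl]ethyl}-6-methyl-1,2-dioxan-3-yl]propanoate
Product: 23 methyl (2S)-2-[(3S,6R)-6-{2-[(1S)-1-hydroxy-2,2-dimethyl-6-methylidenecyclohexyl]ethyl}-6-methyl-1,2-dioxan-3-yl]propanoate
Conditions: HF·pyridine, THF, 0 °C to rt
Reagents that add atoms: none
Why: HF·pyridine cleaves the tertiary silyl ether and triggers the acid-type Peterson elimination of the β-hydroxysilane, which can only give the exocyclic C2=CH2 alkene; the dialkyl peroxide and ester should tolerate these non-basic conditions.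

**Compound list**

1 | ethyl (2-methyl-1,3-dioxolan-2-yl)acetate | CCOC(=O)CC1(C)OCCO1 | starting material
2 | (2-methyl-1,3-dioxolan-2-yl)acetaldehyde | O=CCC1(C)OCCO1 | intermediate
3 | 3,3-dimethylcyclobutan-1-one | CC1(C)CC(=O)C1 | starting material
4 | 2-[1-hydroxy-2-(2-methyl-1,3-dioxolan-2-yl)ethyl]-3,3-dimethylcyclobutan-1-one (aldol adduct, formed as lithium alkoxide, diastereomer mixture) | O=C1CC(C)(C)C1C(O)CC2(C)OCCO2 | intermediate
5 | 1-(2,2-dimethyl-4-oxocyclobutyl)-2-(2-methyl-1,3-dioxolan-2-yl)ethyl methanesulfonate | O=C1CC(C)(C)C1C(OS(C)(=O)=O)CC2(C)OCCO2 | intermediate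
6 | 3,3-dimethyl-2-[2-(2-methyl-1,3-dioxolan-2-yl)ethylidene]cyclobutan-1-one (E/Z mixture) | O=C1CC(C)(C)C1=CCC2(C)OCCO2 | intermediate
7 | (1R)-3,3-dimethyl-2-[2-(2-methyl-1,3-dioxolan-2-yl)ethylidene]cyclobutan-1-ol | O[C@@H]1CC(C)(C)C1=CCC2(C)OCCO2 | intermediate
8 | (3S,4R)-6,6-dimethyl-2-[(2-methyl-1,3-dioxolan-2-yl)methyl]-1-oxaspiro[2.3]hexan-4-ol (C2 epimers) | O[C@@H]1CC(C)(C)[C@]12OC2CC3(C)OCCO3 | intermediate
9 | (1R,2S)-3,3-dimethyl-2-[2-(2-methyl-1,3-dioxolan-2-yl)ethyl]cyclobutane-1,2-diol | O[C@@H]1CC(C)(C)[C@@]1(O)CCC2(C)OCCO2 | intermediate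
10 | (2S)-2-hydroxy-3,3-dimethyl-2-[2-(2-methyl-1,3-dioxolan-2-yl)ethyl]cyclobutan-1-one | O=C1CC(C)(C)[C@@]1(O)CCC2(C)OCCO2 | intermediate
11 | (2S)-3,3-dimethyl-2-[2-(2-methyl-1,3-dioxolan-2-yl)ethyl]-2-(triethylsilyloxy)cyclobutan-1-one | O=C1CC(C)(C)[C@@]1(O[Si](CC)(CC)CC)CCC2(C)OCCO2 | intermediate
12 | ethylene | C=C | starting material
13 | (2S)-3,3-dimethyl-2-[2-(2-methyl-1,3-dioxolan-2-yl)ethyl]-2-(triethylsilyloxy)cyclohexan-1-one | O=C1CCCC(C)(C)[C@@]1(O[Si](CC)(CC)CC)CCC2(C)OCCO2 | intermediate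
14 | (2S)-3,3-dimethyl-2-(3-oxobutyl)-2-(triethylsilyloxy)cyclohexan-1-one | O=C1CCCC(C)(C)[C@@]1(O[Si](CC)(CC)CC)CCC(C)=O | intermediate
15 | (but-3-en-1-yl)triphenylphosphonium bromide | C=CCC[P+](c1ccccc1)(c1ccccc1)c1ccccc1.[Br-] | starting material
16 | (2S)-3,3-dimethyl-2-(3-methylhepta-3,6-dien-1-yl)-2-(triethylsilyloxy)cyclohexan-1-one (E/Z mixture) | O=C1CCCC(C)(C)[C@@]1(O[Si](CC)(CC)CC)CCC(C)=CCC=C | intermediate
17 | (2S)-3,3-dimethyl-2-(3-methylhepta-3,6-dien-1-yl)-2-(triethylsilyloxy)-1-[(trimethylsilyl)methyl]cyclohexan-1-ol (C1 epimers) | OC1(C[Si](C)(C)C)CCCC(C)(C)[C@@]1(O[Si](CC)(CC)CC)CCC(C)=CCC=C | intermediate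
18 | methyl methacrylate | C=C(C)C(=O)OC | starting material
19 | methyl (2E)-8-[(1S)-2-hydroxy-6,6-dimethyl-1-(triethylsilyloxy)-2-[(trimethylsilyl)methyl]cyclohexyl]-2,6-dimethylocta-2,6-dienoate (6E/6Z mixture) | OC1(C[Si](C)(C)C)CCCC(C)(C)[C@@]1(O[Si](CC)(CC)CC)CCC(C)=CC/C=C(\C)C(=O)OC | intermediate
20 | methyl (2E)-8-[(1S)-2-hydroxy-6,6-dimethyl-1-(triethylsilyloxy)-2-[(trimethylsilyl)methyl]cyclohexyl]-2,6-dimethyl-6-[(triethylsilyl)peroxy]oct-2-enoate (C6′ epimers) | OC1(C[Si](C)(C)C)CCCC(C)(C)[C@@]1(O[Si](CC)(CC)CC)CCC(C)(OO[Si](CC)(CC)CC)CC/C=C(\C)C(=O)OC | intermediate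
21 | methyl (2E)-6-hydroperoxy-8-[(1S)-2-hydroxy-6,6-dimethyl-1-(triethylsilyloxy)-2-[(trimethylsilyl)methyl]cyclohexyl]-2,6-dimethyloct-2-enoate | OC1(C[Si](C)(C)C)CCCC(C)(C)[C@@]1(O[Si](CC)(CC)CC)CCC(C)(OO)CC/C=C(\C)C(=O)OC | intermediate
22 | methyl (2S)-2-[(3S,6R)-6-{2-[(1S)-2-hydroxy-6,6-dimethyl-1-(triethylsilyloxy)-2-[(trimethylsilyl)methyl]cyclohexyl]ethyl}-6-methyl-1,2-dioxan-3-yl]propanoate | OC1(C[Si](C)(C)C)CCCC(C)(C)[C@@]1(O[Si](CC)(CC)CC)CC[C@@]2(C)CC[C@@H]([C@H](C)C(=O)OC)OO2 | intermediate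
23 | methyl (2S)-2-[(3S,6R)-6-{2-[(1S)-1-hydroxy-2,2-dimethyl-6-methylidenecyclohexyl]ethyl}-6-methyl-1,2-dioxan-3-yl]propanoate | C=C1CCCC(C)(C)[C@@]1(O)CC[C@@]1(C)CC[C@@H]([C@H](C)C(=O)OC)OO1 | target

**Totals**

Total step count: 15. Longest linear sequence: 15 steps (1 to 23).

**Steps most likely to fail**

1. Step 8 (proposed new method). Oxidative addition into the hindered ketone may be slow or occur at the C(O)–C1 bond. The acyl–alkyl rhodacycle may lose CO to give a cyclopropane, or after ethylene insertion undergo β-hydride elimination to an open-chain enone. Fallback with known chemistry, setting out from 11 and returning at 13: two successive one-carbon ring expansions with diazomethane. CH2N2 in Et2O/MeOH at 0 °C should convert the strained cyclobutanone, by migration of the unsubstituted CH2 and not of the oxygenated quaternary carbon, into (2S)-3,3-dimethyl-2-[2-(2-methyl-1,3-dioxolan-2-yl)ethyl]-2-(triethylsilyloxy)cyclopentan-1-one F1. A second homologation of F1 (CH2N2, BF3·OEt2, −78 °C) on the same side should give 13. The two ring bonds are then made one after the other.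

2. Step 13. O2 captures the planar tertiary C6′ radical from both faces, so part of the material enters the C6′-epimeric series; hydrogen-atom transfer may also reach the conjugated ester.

3. Step 14. The conjugate addition is reversible and the ester enolate is protonated without strong bias, so C3′/Cα epimers are expected; amine-induced fragmentation at C3′–H can also erode the peroxide. Fallback, setting out from 17 and returning at 22:
   - Cross-metathesis with 4-benzyl-3-(2-methylprop-2-enoyl)-1,3-oxazolidin-2-one (the enantiomer that leads to the 3′S,αS series; same ruthenium catalyst) gives 4-benzyl-3-{(2E)-8-[(1S)-2-hydroxy-6,6-dimethyl-1-(triethylsilyloxy)-2-[(trimethylsilyl)methyl]cyclohexyl]-2,6-dimethylocta-2,6-dienoyl}-1,3-oxazolidin-2-one F2.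
   - Co(acac)2/O2/Et3SiH gives the C6′ triethylsilyl peroxide of F2, 4-benzyl-3-{(2E)-8-[(1S)-2-hydroxy-6,6-dimethyl-1-(triethylsilyloxy)-2-[(trimethylsilyl)methyl]cyclohexyl]-2,6-dimethyl-6-[(triethylsilyl)peroxy]oct-2-enoyl}-1,3-oxazolidin-2-one F3.
   - Et2NH in CF3CH2OH frees the corresponding hydroperoxide, 4-benzyl-3-{(2E)-6-hydroperoxy-8-[(1S)-2-hydroxy-6,6-dimethyl-1-(triethylsilyloxy)-2-[(trimethylsilyl)methyl]cyclohexyl]-2,6-dimethyloct-2-enoyl}-1,3-oxazolidin-2-one F4, which cyclises to 4-benzyl-3-{(2S)-2-[(3S,6R)-6-{2-[(1S)-2-hydroxy-6,6-dimethyl-1-(triethylsilyloxy)-2-[(trimethylsilyl)methyl]cyclohexyl]ethyl}-6-methyl-1,2-dioxan-3-yl]propanoyl}-1,3-oxazolidin-2-one F5.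
   - Sm(OTf)3 in MeOH converts F5 into the methyl ester 22 without base.
   
   The auxiliary is meant to control the face of addition at C3′ and the protonation at Cα. Its sense of induction is not established for this substrate, and the enantiomer required would be assigned by a test reaction.

Further compounds

F1 | step 8 | (2S)-3,3-dimethyl-2-[2-(2-methyl-1,3-dioxolan-2-yl)ethyl]-2-(triethylsilyloxy)cyclopentan-1-one | O=C1CCC(C)(C)[C@@]1(O[Si](CC)(CC)CC)CCC2(C)OCCO2
F2 | step 14 | 4-benzyl-3-{(2E)-8-[(1S)-2-hydroxy-6,6-dimethyl-1-(triethylsilyloxy)-2-[(trimethylsilyl)methyl]cyclohexyl]-2,6-dimethylocta-2,6-dienoyl}-1,3-oxazolidin-2-one (auxiliary drawn without its configuration in F2–F5) | OC1(C[Si](C)(C)C)CCCC(C)(C)[C@@]1(O[Si](CC)(CC)CC)CCC(C)=CC/C=C(\C)C(=O)N2C(Cc3ccccc3)COC2=O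
F3 | step 14 | 4-benzyl-3-{(2E)-8-[(1S)-2-hydroxy-6,6-dimethyl-1-(triethylsilyloxy)-2-[(trimethylsilyl)methyl]cyclohexyl]-2,6-dimethyl-6-[(triethylsilyl)peroxy]oct-2-enoyl}-1,3-oxazolidin-2-one | OC1(C[Si](C)(C)C)CCCC(C)(C)[C@@]1(O[Si](CC)(CC)CC)CCC(C)(OO[Si](CC)(CC)CC)CC/C=C(\C)C(=O)N2C(Cc3ccccc3)COC2=O
F4 | step 14 | 4-benzyl-3-{(2E)-6-hydroperoxy-8-[(1S)-2-hydroxy-6,6-dimethyl-1-(triethylsilyloxy)-2-[(trimethylsilyl)methyl]cyclohexyl]-2,6-dimethyloct-2-enoyl}-1,3-oxazolidin-2-one | OC1(C[Si](C)(C)C)CCCC(C)(C)[C@@]1(O[Si](CC)(CC)CC)CCC(C)(OO)CC/C=C(\C)C(=O)N2C(Cc3ccccc3)COC2=O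
F5 | step 14 | 4-benzyl-3-{(2S)-2-[(3S,6R)-6-{2-[(1S)-2-hydroxy-6,6-dimethyl-1-(triethylsilyloxy)-2-[(trimethylsilyl)methyl]cyclohexyl]ethyl}-6-methyl-1,2-dioxan-3-yl]propanoyl}-1,3-oxazolidin-2-one | OC1(C[Si](C)(C)C)CCCC(C)(C)[C@@]1(O[Si](CC)(CC)CC)CC[C@@]2(C)CC[C@@H]([C@H](C)C(=O)N3C(Cc4ccccc4)COC3=O)OO2
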